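Halimane numbering is used throughout. The plan rests on cutting ring A at C1–C2 and C3–C4, which releases C2–C3 as an ethylene 1,2-dipole, phenyl vinyl sulfone. The key step exploits two features: C4 is α to the C18 carbonyl and allylic to the ring-B C5=C6 bond, and C1 is an exocyclic methylene on C10. Its precursor is a monocyclic ring-B ester, a C4 epimer mixture with a chloromethyl arm on C10. Deprotonation merges both epimers into one dienolate; C4 adds to the sulfone, and the resulting C2 carbanion displaces chloride at C1. One operation closes ring A, builds the C4 quaternary centre and keeps C5=C6 in place.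

Key step: step 12

Assumption: methyl hydrogen (R)-3-methylglutarate 5 is taken as commercial. The C4–H centre of 19 and the sulfonyl-bearing C2 of 22 and 23 are epimer mixtures that the route erases, so their SMILES carry no descriptor there. TBS = tert-butyldimethylsilyl.

Step 1
Reactants: 1 3,4-dimethylanisole
Product: 3 3,4-dimethylcyclohex-3-en-1-one, via Birch diene 2 (not isolated)
Conditions: Li, NH3(l), t-BuOH, THF, −78 to −33 °C; then (CO2H)2, MeOH–H2O, rt
Reagents that add atoms: water, O
Why: Birch reduction places the methoxy and both methyl groups on the two surviving double bonds, and mild oxalic-acid hydrolysis of the enol ether then frees the β,γ-unsaturated ketone without conjugation, so that a flat arene becomes the ring-B carbocycle (no stereocentre yet).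

Step 2
Reactants: 3 3,4-dimethylcyclohex-3-en-1-one
Product: 4 (4S)-3,4-dimethylcyclohex-2-en-1-one
Conditions: cinchona-derived chiral primary–tertiary diamine (10 mol %), carboxylic acid co-catalyst (20 mol %), toluene, rt
Reagents that add atoms: none
Why: Enantioselective β,γ-to-α,β enone isomerisation by cooperative iminium–base (dienamine) organocatalysis, in which the chiral ammonium site protonates one face of the γ-carbon and so sets C8 as S, the pseudo-enantiomeric catalyst being chosen accordingly.

Step 3
Reactants: 5 methyl hydrogen (R)-3-methylglutarate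
Product: 6 methyl (3R)-5-hydroxy-3-methylpentanoate
Conditions: BH3·SMe2, THF, −10 °C to rt; MeOH quench
Reagents that add atoms: none
Why: Chemoselective borane reduction of a carboxylic acid beside a methyl ester differentiates the two chain ends (acid carbon = C11, ester carbon = C15) and leaves the C13 stereocentre untouched.

Step 4
Reactants: 6 methyl (3R)-5-hydroxy-3-methylpentanoate
Product: 7 methyl (3S)-5-bromo-3-methylpentanoate
Conditions: CBr4, PPh3, CH2Cl2, 0 °C
Reagents that add atoms: carbon tetrabromide, BrC(Br)(Br)Br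
Why: The Appel reaction brominates the primary alcohol under neutral SN2 conditions, outruns lactonisation and does not touch C13 (the descriptor changes only through CIP priorities).

Step 5
Reactants: 7 methyl (3S)-5-bromo-3-methylpentanoate
Product: 8 (3S)-5-bromo-3-methylpentan-1-ol
Conditions: DIBAL-H (2.2 equiv), CH2Cl2, −78 to 0 °C; Rochelle salt work-up
Reagents that add atoms: none
Why: DIBAL-H reduces the ester to the primary alcohol, and a primary alkyl bromide is inert to it at low temperature.

Step 6
Reactants: 8 (3S)-5-bromo-3-methylpentan-1-ol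
Product: 9 [(3S)-5-bromo-3-methylpentyl]oxy-tert-butyldimethylsilane
Conditions: TBSCl, imidazole, DMF, rt
Reagents that add atoms: tert-butyldimethylsilyl chloride, CC(C)(C)[Si](C)(C)Cl
Why: Standard silylation of the primary alcohol masks the future C15 carboxyl carbon against organometallic reagents and amide bases.

Step 7
Reactants: 9 [(3S)-5-bromo-3-methylpentyl]oxy-tert-butyldimethylsilane; 4 (4S)-3,4-dimethylcyclohex-2-en-1-one
Product: 11 [(3R,4S)-3-[(3R)-5-(TBSO)-3-methylpentyl]-3,4-dimethylcyclohex-1-en-1-yl]oxytrimethylsilane, via Grignard reagent 10 (not isolated)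
Conditions: 9, Mg, THF, rt to 40 °C; then CuBr·SMe2 (10 mol %), HMPA, TMSCl, 4, THF, −78 °C; Et3N, pentane work-up
Reagents that add atoms: chlorotrimethylsilane, C[Si](C)(C)Cl
Why: Chlorosilane-accelerated copper-catalysed conjugate addition of a Grignard reagent to a β,β-disubstituted enone proceeds by axial attack anti to the C8 methyl group, which sets the C9 quaternary centre (side chain trans, C9 methyl cis to the C8 methyl), and silylation stores the enolate regiospecifically as the C5=C10 enol ether.

Step 8
Reactants: 11 [(3R,4S)-3-[(3R)-5-(TBSO)-3-methylpentyl]-3,4-dimethylcyclohex-1-en-1-yl]oxytrimethylsilane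
Product: 14 (3R,4S)-3-[(3R)-5-(TBSO)-3-methylpentyl]-3,4-dimethyl-2-methylidenecyclohexan-1-one, via Mannich base 12 (not isolated), via methiodide 13 (not isolated)
Conditions: Eschenmoser's salt, CH2Cl2, rt; MeI, rt; DBU, rt
Reagents that add atoms: Eschenmoser's salt (dimethylmethylideneammonium iodide), C=[N+](C)C.[I-]
Why: The Mannich reaction of the silyl enol ether at C10, followed by quaternisation and Hofmann-type β-elimination, is a regiospecific α-methylenation that brings in C1.

Step 9
Reactants: 14 (3R,4S)-3-[(3R)-5-(TBSO)-3-methylpentyl]-3,4-dimethyl-2-methylidenecyclohexan-1-one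
Product: 15 (2S,3R,4S)-2-(chloromethyl)-3-[(3R)-5-(TBSO)-3-methylpentyl]-3,4-dimethylcyclohexan-1-one
Conditions: HCl (1 M in Et2O, 1.2 equiv), CH2Cl2, −78 to −30 °C
Reagents that add atoms: hydrogen chloride, Cl
Why: In this conjugate hydrochlorination chloride adds to C1 and the enol ketonises by axial protonation of C10 on the α face, anti to the axial C9 methyl group, which should give the isomer with CH2Cl, side chain and C8 methyl all equatorial (also the thermodynamic one); brief anhydrous acid at low temperature spares the silyl ether.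

Step 10
Reactants: 15 (2S,3R,4S)-2-(chloromethyl)-3-[(3R)-5-(TBSO)-3-methylpentyl]-3,4-dimethylcyclohexan-1-one
Product: 16 (4S,5R,6S)-6-(chloromethyl)-5-[(3R)-5-(TBSO)-3-methylpentyl]-4,5-dimethylcyclohex-1-en-1-yl trifluoromethanesulfonate
Conditions: KHMDS, THF, −78 °C (ketone added to base); Comins' reagent, −78 °C
Reagents that add atoms: Comins' reagent, FC(F)(F)S(=O)(=O)N(c1ccc(Cl)cn1)S(=O)(=O)C(F)(F)F
Why: Kinetic enolate formation and O-triflation work because the base takes a proton from the unhindered C6 methylene and not from the C10 methine shielded by C9 and CH2Cl, so the future C5=C6 bond is fixed and β-elimination of chloride is avoided.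

Step 11
Reactants: 16 (4S,5R,6S)-6-(chloromethyl)-5-[(3R)-5-(TBSO)-3-methylpentyl]-4,5-dimethylcyclohex-1-en-1-yl trifluoromethanesulfonate; 17 methyl 2-bromopropanoate (racemic)
Product: 19 methyl 2-[(4S,5R,6S)-6-(chloromethyl)-5-[(3R)-5-(TBSO)-3-methylpentyl]-4,5-dimethylcyclohex-1-en-1-yl]propanoate (both epimers at halimane C4), via Reformatsky reagent 18 (not isolated)
Conditions: 17, Zn (TMSCl-activated), THF, rt; then 16, Pd2(dba)3 (2.5 mol %), XPhos (6 mol %), THF, 50 °C
Reagents that add atoms: none
Why: Negishi-type cross-coupling of a Reformatsky reagent with an alkenyl triflate forms C4–C5; the primary alkyl chloride is inert to Pd(0) here, and the new C4–H centre may be a mixture because step 12 erases it.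

Step 12
Reactants: 19 methyl 2-[(4S,5R,6S)-6-(chloromethyl)-5-[(3R)-5-(TBSO)-3-methylpentyl]-4,5-dimethylcyclohex-1-en-1-yl]propanoate; 20 phenyl vinyl sulfone
Product: 23 methyl (1R,4aS,5R,6S)-3-(phenylsulfonyl)-5-[(3R)-5-(TBSO)-3-methylpentyl]-1,5,6-trimethyl-1,2,3,4,4a,5,6,7-octahydronaphthalene-1-carboxylate (epimers at halimane C2), via lithium dienolate 21 (not isolated), via sulfonyl carbanion 22 (not isolated)
Conditions: LDA (1.1 equiv), THF, −78 °C; 20 (1.05 equiv), −78 °C; DMPU, −78 °C to rt
Reagents that add atoms: none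
Why: LDA removes the doubly activated C4–H (α to the ester, allylic to C5=C6) from both epimers of 19 to give the single dienolate 21, whose α-carbon C4 adds to the β-carbon of 20 (C3–C4 bond, C5=C6 stays where it is), and on warming the α-sulfonyl carbanion 22 (C2) displaces chloride from C1 (C1–C2 bond). The closest known reaction type is the Michael-initiated ring closure, here conjugate addition of an ester enolate to a vinyl sulfone followed by intramolecular sulfone alkylation, a formal [4+2] annulation in which 20 serves as an ethylene 1,2-dipole. Ring A closes in the 6-exo-tet mode through a chair-like transition state. C4 is controlled by C10: the CH2Cl arm fills the β quadrant next to C4, so the dienolate twists to put its methyl group toward C10–H and the bulky lithium enolate terminus toward C6–H, 20 approaches from the open α face, and rotation about C4–C5 before closure places CO2Me α (axial) and CH3 β (equatorial), i.e. 4R; the same isomer is preferred in the closing chair (smaller ester axial), so any retro-Michael equilibration of 22 funnels the same way. C2 forms as an inconsequential epimer mixture that step 13 erases. The step needs α- over γ-attack (C6), Michael addition before any alkylation, and substitution over elimination; these are secured by the higher charge density at the α-carbon of a lithium dienolate under kinetic conditions, by a chloride that is inert toward 21 at −78 °C, and by the intramolecular six-membered closure in THF–DMPU.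

Step 13
Reactants: 23 methyl (1R,4aS,5R,6S)-3-(phenylsulfonyl)-5-[(3R)-5-(TBSO)-3-methylpentyl]-1,5,6-trimethyl-1,2,3,4,4a,5,6,7-octahydronaphthalene-1-carboxylate
Product: 24 methyl (1R,4aS,5R,6S)-5-[(3R)-5-(TBSO)-3-methylpentyl]-1,5,6-trimethyl-1,2,3,4,4a,5,6,7-octahydronaphthalene-1-carboxylate
Conditions: Mg turnings, MeOH, rt to 50 °C
Reagents that add atoms: none
Why: Reductive desulfonylation by electron transfer from magnesium in methanol replaces the C2 sulfonyl group by hydrogen, merges both C2 epimers and spares ester, silyl ether and the trisubstituted alkene.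

Step 14
Reactants: 24 methyl (1R,4aS,5R,6S)-5-[(3R)-5-(TBSO)-3-methylpentyl]-1,5,6-trimethyl-1,2,3,4,4a,5,6,7-octahydronaphthalene-1-carboxylate
Product: 25 [(1R,4aS,5R,6S)-5-[(3R)-5-(TBSO)-3-methylpentyl]-1,5,6-trimethyl-1,2,3,4,4a,5,6,7-octahydronaphthalen-1-yl]methanol
Conditions: LiAlH4, THF, 0 °C to reflux
Reagents that add atoms: none
Why: LiAlH4 hydride reduction converts the hindered axial C18 ester to the neopentyl alcohol with no change at C4.

Step 15
Reactants: 25 [(1R,4aS,5R,6S)-5-[(3R)-5-(TBSO)-3-methylpentyl]-1,5,6-trimethyl-1,2,3,4,4a,5,6,7-octahydronaphthalen-1-yl]methanol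
Product: 26 [(1R,4aS,5R,6S)-5-[(3R)-5-(TBSO)-3-methylpentyl]-1,5,6-trimethyl-1,2,3,4,4a,5,6,7-octahydronaphthalen-1-yl]methyl acetate
Conditions: Ac2O, pyridine, DMAP (cat.), CH2Cl2, rt
Reagents that add atoms: acetic anhydride, CC(=O)OC(C)=O
Why: DMAP-catalysed acetylation of the only free hydroxyl group installs the C18 acetate.

Step 16
Reactants: 26 [(1R,4aS,5R,6S)-5-[(3R)-5-(TBSO)-3-methylpentyl]-1,5,6-trimethyl-1,2,3,4,4a,5,6,7-octahydronaphthalen-1-yl]methyl acetate
Product: 27 (3R)-5-[(1R,2S,5R,8aS)-5-(acetoxymethyl)-1,2,5-trimethyl-1,2,3,5,6,7,8,8a-octahydronaphthalen-1-yl]-3-methylpentanoic acid (target; 4R,8S,9R,10S,13R in halimane numbering)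
Conditions: Jones reagent (CrO3, H2SO4, H2O), acetone, 0 °C
Reagents that add atoms: water, O
Why: In the Jones oxidation the acidic medium cleaves the primary silyl ether and chromic acid takes the liberated alcohol through the aldehyde hydrate to the C15 acid, while the acetate and the hindered trisubstituted alkene should persist at 0 °C.

Compound list
1 | 3,4-dimethylanisole | COc1ccc(C)c(C)c1 | starting material
2 | 1-methoxy-4,5-dimethylcyclohexa-1,4-diene | COC1=CCC(C)=C(C)C1 | intermediate
3 | 3,4-dimethylcyclohex-3-en-1-one | O=C1CCC(C)=C(C)C1 | intermediate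
4 | (4S)-3,4-dimethylcyclohex-2-en-1-one | O=C1CC[C@H](C)C(C)=C1 | intermediate
5 | methyl hydrogen (R)-3-methylglutarate | OC(=O)C[C@@H](C)CC(=O)OC | starting material
6 | methyl (3R)-5-hydroxy-3-methylpentanoate | OCC[C@@H](C)CC(=O)OC | intermediate
7 | methyl (3S)-5-bromo-3-methylpentanoate | BrCC[C@@H](C)CC(=O)OC | intermediate
8 | (3S)-5-bromo-3-methylpentan-1-ol | BrCC[C@@H](C)CCO | intermediate
9 | [(3S)-5-bromo-3-methylpentyl]oxy-tert-butyldimethylsilane | BrCC[C@@H](C)CCO[Si](C)(C)C(C)(C)C | intermediate
10 | bromo[(3S)-5-(TBSO)-3-methylpentyl]magnesium | Br[Mg]CC[C@@H](C)CCO[Si](C)(C)C(C)(C)C | intermediate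
11 | trimethylsilyl enol ether, C5=C10, (3R,4S) ring, (3R) side chain | C1=C(O[Si](C)(C)C)CC[C@H](C)[C@@]1(C)CC[C@@H](C)CCO[Si](C)(C)C(C)(C)C | intermediate
12 | 2-(dimethylaminomethyl) ketone (Mannich base, C10 epimers) | CN(C)CC1C(=O)CC[C@H](C)[C@@]1(C)CC[C@@H](C)CCO[Si](C)(C)C(C)(C)C | intermediate
13 | trimethylammonium iodide of 12 | [I-].C[N+](C)(C)CC1C(=O)CC[C@H](C)[C@@]1(C)CC[C@@H](C)CCO[Si](C)(C)C(C)(C)C | intermediate
14 | (3R,4S)-3-[(3R)-5-(TBSO)-3-methylpentyl]-3,4-dimethyl-2-methylidenecyclohexan-1-one | C=C1C(=O)CC[C@H](C)[C@@]1(C)CC[C@@H](C)CCO[Si](C)(C)C(C)(C)C | intermediate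
15 | (2S,3R,4S)-2-(chloromethyl)-3-[(3R)-5-(TBSO)-3-methylpentyl]-3,4-dimethylcyclohexan-1-one | ClC[C@@H]1C(=O)CC[C@H](C)[C@@]1(C)CC[C@@H](C)CCO[Si](C)(C)C(C)(C)C | intermediate
16 | (4S,5R,6S)-6-(chloromethyl)-5-[(3R)-5-(TBSO)-3-methylpentyl]-4,5-dimethylcyclohex-1-en-1-yl triflate | ClC[C@@H]1C(OS(=O)(=O)C(F)(F)F)=CC[C@H](C)[C@@]1(C)CC[C@@H](C)CCO[Si](C)(C)C(C)(C)C | intermediate
17 | methyl 2-bromopropanoate (racemic) | COC(=O)C(C)Br | starting material
18 | bromo(1-methoxy-1-oxopropan-2-yl)zinc | COC(=O)C(C)[Zn]Br | intermediate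
19 | methyl 2-[(4S,5R,6S)-6-(chloromethyl)-5-[(3R)-5-(TBSO)-3-methylpentyl]-4,5-dimethylcyclohex-1-en-1-yl]propanoate (C4 epimers) | ClC[C@@H]1C(C(C)C(=O)OC)=CC[C@H](C)[C@@]1(C)CC[C@@H](C)CCO[Si](C)(C)C(C)(C)C | intermediate
20 | phenyl vinyl sulfone | C=CS(=O)(=O)c1ccccc1 | starting material
21 | lithium dienolate of 19 | [Li+].ClC[C@@H]1C(C(C)=C([O-])OC)=CC[C@H](C)[C@@]1(C)CC[C@@H](C)CCO[Si](C)(C)C(C)(C)C | intermediate
22 | lithiated Michael adduct (4R, carbanion at C2) | [Li+].ClC[C@@H]1C([C@](C)(C(=O)OC)C[CH-]S(=O)(=O)c2ccccc2)=CC[C@H](C)[C@@]1(C)CC[C@@H](C)CCO[Si](C)(C)C(C)(C)C | intermediate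
23 | bicyclic C2-phenylsulfonyl C18 methyl ester (1R,4aS,5R,6S; C2 epimers) | COC(=O)[C@]1(C)CC(S(=O)(=O)c3ccccc3)C[C@@H]2C1=CC[C@H](C)[C@@]2(C)CC[C@@H](C)CCO[Si](C)(C)C(C)(C)C | intermediate
24 | bicyclic C18 methyl ester (1R,4aS,5R,6S) | COC(=O)[C@]1(C)CCC[C@@H]2C1=CC[C@H](C)[C@@]2(C)CC[C@@H](C)CCO[Si](C)(C)C(C)(C)C | intermediate
25 | C18 primary alcohol | OC[C@]1(C)CCC[C@@H]2C1=CC[C@H](C)[C@@]2(C)CC[C@@H](C)CCO[Si](C)(C)C(C)(C)C | intermediate
26 | C18 acetate, C15 TBS ether | CC(=O)OC[C@]1(C)CCC[C@@H]2C1=CC[C@H](C)[C@@]2(C)CC[C@@H](C)CCO[Si](C)(C)C(C)(C)C | intermediate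
27 | (4R,8S,9R,10S,13R)-18-acetoxyhalim-5-en-15-oic acid | CC(=O)OC[C@]1(C)CCC[C@@H]2C1=CC[C@H](C)[C@@]2(C)CC[C@@H](C)CC(=O)O | target

Total step count: 16
Longest linear sequence: 14 steps (steps 3–16, from 5)

Steps most likely to fail

1. Step 12. The acceptor may approach the wrong face of C4 or bond at the γ-carbon C6. The sulfone may oligomerise anionically, or loss of HCl may outrun ring closure. The fallback sets out from 16 and comes back at 24, and it leaves the C4 methyl group out until ring A is rigid. Triflate 16 is coupled as in step 11 with the Reformatsky reagent of methyl bromoacetate, bromo(2-methoxy-2-oxoethyl)zinc F1, to give the lower homologue of 19 without the C4 methyl group F2. The same vinyl sulfone annulation is run with two equivalents of LDA, because the first adduct re-forms a dienolate by proton transfer, and should give the bicyclic C4–H sulfonyl ester F3. Mg in MeOH then gives the bicyclic C4–H ester F4. Deconjugative α-methylation of its dienolate (LDA, MeI) sets C4 on the bicycle: methyl iodide takes the equatorial β trajectory and leaves the ester axial, which is 24.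

2. Step 10. Deprotonation may stray to C10 and be followed by loss of chloride, or the enolate may equilibrate before triflation. Imperfect facial selectivity in the ketonisation of step 9 would also surface here. The fallback sets out from 14 and comes back at 19, and it avoids the β-chloro ketone altogether. Enone 14 can enolise only toward C6, so KHMDS and Comins' reagent give the cross-conjugated dienyl triflate F5. Coupling with 18 as in step 11 gives the dienyl propanoate F6. 9-BBN adds to the exocyclic methylene (boron to C1, hydrogen to C10 from the α face) to give the B-alkyl-9-BBN adduct F7. Sodium perborate gives the C1 primary alcohol F8, which is chlorinated at once under Appel conditions (PPh3, CCl4) to 19.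

3. Step 11. Oxidative addition and transmetalation may be slow at the hindered alkenyl triflate, with reduction of the triflate or migration of the double bond into conjugation. The fallback sets out from 16 and comes back at 19, and it swaps the sp3 zinc partner for an sp2 tin partner. Stille coupling of 16 with methyl 2-(tributylstannyl)acrylate (Pd(PPh3)4, LiCl, CuI, DMF) gives the 2-cyclohexenyl acrylate F9. Conjugate reduction with Stryker's reagent then delivers hydride to the acrylate CH2, which becomes the C4 methyl group of 19.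

Further compounds
F1 | step 12 | bromo(2-methoxy-2-oxoethyl)zinc | COC(=O)C[Zn]Br
F2 | step 12 | lower homologue of 19 without the C4 methyl group (cyclohexenyl acetate, ring and chain stereocentres as in 19) | ClC[C@@H]1C(CC(=O)OC)=CC[C@H](C)[C@@]1(C)CC[C@@H](C)CCO[Si](C)(C)C(C)(C)C
F3 | step 12 | bicyclic C4–H sulfonyl ester (23 without the C4 methyl group, C2 and C4 epimers) | COC(=O)C1CC(S(=O)(=O)c3ccccc3)C[C@@H]2C1=CC[C@H](C)[C@@]2(C)CC[C@@H](C)CCO[Si](C)(C)C(C)(C)C
F4 | step 12 | bicyclic C4–H ester (24 without the C4 methyl group, C4 epimers) | COC(=O)C1CCC[C@@H]2C1=CC[C@H](C)[C@@]2(C)CC[C@@H](C)CCO[Si](C)(C)C(C)(C)C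
F5 | step 10 | cross-conjugated dienyl triflate (C10=C1H2, C5(OTf)=C6) | C=C1C(OS(=O)(=O)C(F)(F)F)=CC[C@H](C)[C@@]1(C)CC[C@@H](C)CCO[Si](C)(C)C(C)(C)C
F6 | step 10 | dienyl propanoate (C10=C1H2, C5=C6, C4 epimers) | C=C1C(C(C)C(=O)OC)=CC[C@H](C)[C@@]1(C)CC[C@@H](C)CCO[Si](C)(C)C(C)(C)C
F7 | step 10 | B-alkyl-9-BBN adduct (boron on C1, 10-H α) | C1CC2CCCC(C1)B2C[C@@H]3C(C(C)C(=O)OC)=CC[C@H](C)[C@@]3(C)CC[C@@H](C)CCO[Si](C)(C)C(C)(C)C
F8 | step 10 | C1 primary alcohol (19 with OH in place of Cl) | OC[C@@H]1C(C(C)C(=O)OC)=CC[C@H](C)[C@@]1(C)CC[C@@H](C)CCO[Si](C)(C)C(C)(C)C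
F9 | step 11 | 2-cyclohexenyl acrylate (19 with C4=CH2 in place of C4H–CH3) | ClC[C@@H]1C(C(=C)C(=O)OC)=CC[C@H](C)[C@@]1(C)CC[C@@H](C)CCO[Si](C)(C)C(C)(C)C
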